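Early times come first, so I began with the opening readings of the flasks below, each a closed, stirred mixture at the same temperature.

| flask | starting material | partner | free catalyst | time |
|---|---|---|---|---|
| dusk | 0.800 M | 0.800 M | 0.0640 M |  |
| noon | 0.800 M | 2.40 M | 0.0640 M |  |
| dawn | 0.800 M | 0.800 M | 0.0320 M |  |
| midnight | 0.320 M | 0.320 M | 0.0640 M | 17 min |

| run | time / min | [starting material] / M |
|---|---|---|
| dusk run | 0.76 | 0.789 |
| dusk run | 2.3 | 0.766 |
| dusk run | 4.4 | 0.720 |
| dusk run | 6.9 | 0.638 |
| dusk run | 9.9 | 0.527 |
| dusk run | 13 | 0.412 |
| dusk run | 17 | 0.302 |
| noon run | 0.76 | 0.795 |
| noon run | 2.3 | 0.759 |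
| noon run | 4.4 | 0.599 |
| noon run | 6.9 | 0.248 |
| noon run | 9.9 | 0.058 |
| noon run | 13 | 0.013 |
| noon run | 17 | 0.004 |
| dawn run | 0.76 | 0.808 |
| dawn run | 2.3 | 0.794 |
| dawn run | 4.4 | 0.780 |
| dawn run | 6.9 | 0.736 |
| dawn run | 9.9 | 0.684 |
| dawn run | 13 | 0.584 |
| dawn run | 17 | 0.456 |

(scatter of a reading: 0.004 M)

- how the opening rate goes with [partner] round the charge of the dusk run: the exponent of the rate at two percent of starting material gone to target
- how the opening rate goes with [free catalyst] round the charge of the dusk run: the exponent of the rate at two percent of starting material gone to target
- starting material in the midnight run at 17 min, as a share of the starting material charged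

- Overall: starting material + partner -> target, with free catalyst as catalyst.
- Constant volume, constant temperature.
- The analysis sees a species whether free or bound.
- "The second partner" is partner.
- An order is taken over about fifteen percent of the charge, up and down.

In the dusk run, [starting material] fell at 0.0149 M min⁻¹ between the first two readings. Between 9.9 min and 13 min it fell at 0.0371 M min⁻¹, which is faster, although less of both reactants stood in the flask by then. So I read two routes: a seed route running from the start, and a route driven by the target itself, an autocatalytic route.

The dusk charges are equal, so [partner] follows [starting material] there. I divided each rate by [starting material][partner] and wrote the remainder as a seed term plus a coefficient times [target]. The first slope gave 0.0247 L mol⁻¹ min⁻¹ and the later one 0.168 L mol⁻¹ min⁻¹. From these the coefficient came to 0.466 L² mol⁻² min⁻¹ and the seed term to 0.0142 L mol⁻¹ min⁻¹.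

Their ratio is the crossing, the [target] at which the two routes carry equal rate: 0.0305 M. The scatter puts 0.00367 M min⁻¹ on the first slope, about a quarter of it, so the crossing is a rough reading.

The asked rate stands at 0.0160 M of target, below the crossing, so I gave the target route 34.4% of the dusk rate at that point. I took that route as first order in partner, so I expected a small positive partner order.

The forecast gave −0.1 for the partner order and 1.2 for the free-catalyst order, on the ground that “At 2% conversion the seed path carries about 80% of the rate.” For the midnight run it gave 57%. My own share for the seed route at that point in the dusk run was 65.6%, against the forecast's 80%.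

The simulation gave 0.21 for the partner order, 1.3 for the free-catalyst order and 77.7% for the midnight run.

    2 free catalyst ⇌ catalyst dimer, settled at all times (9.580 L mol⁻¹)
    catalyst dimer + starting material + partner → target + catalyst dimer (5.574 L² mol⁻² min⁻¹)
    starting material + partner + target → 2 target (0.4356 L² mol⁻² min⁻¹)
    free catalyst + partner ⇌ idle catalyst-reagent complex, settled at all times (2.840 L mol⁻¹)

In the dusk run, the target-driven step lifts the partner order from −0.11 to 0.21; my share, weighing order one against that lower value, gives 0.272. In the midnight run, the 0.0714 M of target made by 17 min, read through the same coefficient, puts the crossing at 0.0779 M, above the dusk reading, and the target in the midnight run at that time stood below it. Tying up free catalyst as idle catalyst-reagent complex left 77.7% of the starting material there, against 64.6% without that complex.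

The readings are simulated for substances that don't exist, and the scatter is random.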